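## Retrosynthetic overview

1. Target ⇒ 6β-OH / 7α-OTBS / 15-OTBS precursor: the hindered 6β-OH is acylated last, then both silyl ethers are removed.
2. The 13E allylic alcohol ⇒ enoate ⇒ Z enol phosphate + Me2CuLi ⇒ β-keto ester. The key C13–C14 bond comes from an intermolecular Claisen condensation of a C17 N-acylimidazole (fragment 1) with potassium ethyl malonate (fragment 2).
3. Ring B oxygens: 6β-OH by α-face hydride reduction of a 6-ketone; 7α-OH by α-face hydroxylation of the dienolate of a 7-en-6-one.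
4. The 7-en-6-one ⇒ 17-nor-8-ketone (Saegusa–Ito, MeLi, oxidative 1,3-transposition) ⇒ sclareol by side-chain degradation, exocyclic dehydration and alkene cleavage.
5. No ring is formed: rings A and B, with the C5 and C10 configurations, come intact from (−)-sclareol.

Assumption: labdane numbering with α/β face descriptors (β = face of the C10 methyl) is used, so the target is (13E)-7α,15-dihydroxylabda-8,13-dien-6β-yl 3-methylbutanoate; PMB = 4-methoxybenzyl, TBS = tert-butyldimethylsilyl, TMS = trimethylsilyl.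

## Route

Step 1
Reactants: 1 (−)-sclareol
Product: 2 8α-hydroxy-14,15-dinorlabdan-13-one
Conditions: KMnO4, acetone/H2O, 0 °C → rt
Reagents that add atoms: none
Why: Permanganate oxidative degradation of the tertiary vinyl carbinol removes C14 and C15 and leaves the C13 methyl ketone; no ring stereocentre is touched.

Step 2
Reactants: 2 8α-hydroxy-14,15-dinorlabdan-13-one
Product: 4 8α-hydroxy-14,15,16-trinorlabdan-13-oic acid, via tribromomethyl ketone 3 (not isolated)
Conditions: Br2, NaOH, dioxane/H2O, 0 °C → rt; then aq. HCl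
Reagents that add atoms: sodium hydroxide, [Na+].[OH-]
Why: Haloform reaction: exhaustive bromination of the methyl group and hydroxide cleavage of the tribromomethyl ketone remove C16 and give the C13 acid.

Step 3
Reactants: 4 8α-hydroxy-14,15,16-trinorlabdan-13-oic acid
Product: 5 14,15,16-trinorlabdane-8α,13-diol
Conditions: LiAlH4, THF, reflux
Reagents that add atoms: none
Why: Hydride reduction of the acid (or of any δ-lactone formed from it) gives the primary alcohol with all stereocentres unchanged.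

Step 4
Reactants: 5 14,15,16-trinorlabdane-8α,13-diol
Product: 6 13-(4-methoxybenzyloxy)-14,15,16-trinorlabdan-8α-ol
Conditions: NaH, PMBCl, Bu4NI (cat.), THF/DMF, 0 °C → rt
Reagents that add atoms: 4-methoxybenzyl chloride, COc1ccc(CCl)cc1
Why: Williamson etherification occurs only at the primary alcohol because the tertiary 8α-OH is too hindered to be alkylated.

Step 5
Reactants: 6 13-(4-methoxybenzyloxy)-14,15,16-trinorlabdan-8α-ol
Product: 7 13-(4-methoxybenzyloxy)-14,15,16-trinorlabd-8(17)-ene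
Conditions: SOCl2, pyridine, CH2Cl2, −78 °C
Reagents that add atoms: none
Why: E2 dehydration through the chlorosulfite: the equatorial 8α leaving group has only C17–H bonds anti-periplanar, so the exocyclic alkene is the major isomer (minor endocyclic isomers are removed after step 6).

Step 6
Reactants: 7 13-(4-methoxybenzyloxy)-14,15,16-trinorlabd-8(17)-ene
Product: 9 13-(4-methoxybenzyloxy)-14,15,16,17-tetranorlabdan-8-one, via 8α,17-diol 8 (not isolated)
Conditions: OsO4 (2 mol %), NaIO4, 2,6-lutidine, dioxane/H2O, rt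
Reagents that add atoms: osmium tetroxide, O=[Os](=O)(=O)=O (catalytic oxygen transfer); sodium periodate, [Na+].[O-]I(=O)(=O)=O (re-oxidant and net oxygen source)
Why: Lemieux–Johnson cleavage (dihydroxylation, then periodate glycol cleavage) of the unhindered 1,1-disubstituted alkene gives the 8-ketone and tolerates the PMB ether.

Step 7
Reactants: 9 13-(4-methoxybenzyloxy)-14,15,16,17-tetranorlabdan-8-one
Product: 11 13-(4-methoxybenzyloxy)-8-(trimethylsilyloxy)-14,15,16,17-tetranorlabd-7-ene, via lithium enolate 10 (not isolated)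
Conditions: LiN(i-Pr)2, THF, −78 °C; TMSCl, Et3N, −78 °C → 0 °C
Reagents that add atoms: chlorotrimethylsilane, C[Si](C)(C)Cl
Why: Kinetic deprotonation takes the C7 methylene rather than the hindered C9 methine, and O-silylation fixes the Δ7 silyl enol ether regioselectively.

Step 8
Reactants: 11 13-(4-methoxybenzyloxy)-8-(trimethylsilyloxy)-14,15,16,17-tetranorlabd-7-ene
Product: 12 13-(4-methoxybenzyloxy)-14,15,16,17-tetranorlabd-6-en-8-one
Conditions: Pd(OAc)2 (1.1 equiv), MeCN, rt
Reagents that add atoms: none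
Why: Saegusa–Ito oxidation: palladation at C7 and syn β-hydride elimination of H6 give the conjugated enone.

Step 9
Reactants: 12 13-(4-methoxybenzyloxy)-14,15,16,17-tetranorlabd-6-en-8-one
Product: 13 13-(4-methoxybenzyloxy)-14,15,16-trinorlabd-6-en-8-ol (mixture of C8 epimers)
Conditions: MeLi, CeCl3, THF, −78 °C
Reagents that add atoms: methyllithium, [Li]C
Why: 1,2-addition of the weakly basic organocerium reagent to the enone carbonyl restores C17; the C8 configuration does not matter because C8 becomes sp2 in step 10.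

Step 10
Reactants: 13 13-(4-methoxybenzyloxy)-14,15,16-trinorlabd-6-en-8-ol
Product: 14 13-(4-methoxybenzyloxy)-14,15,16-trinorlabd-7-en-6-one
Conditions: pyridinium chlorochromate (C5H5NH[CrO3Cl]), 4 Å molecular sieves, CH2Cl2, rt
Reagents that add atoms: pyridinium chlorochromate, [O-][Cr](=O)(=O)Cl.c1cc[nH+]cc1
Why: Babler–Dauben oxidative 1,3-transposition: the tertiary allylic chromate ester rearranges to the C6 chromate, which is oxidised to the 7-en-6-one with the C8 methyl in place.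

Step 11
Reactants: 14 13-(4-methoxybenzyloxy)-14,15,16-trinorlabd-7-en-6-one
Product: 16 7α-hydroxy-13-(4-methoxybenzyloxy)-14,15,16-trinorlabd-8-en-6-one, via potassium dienolate 15 (not isolated)
Conditions: KN(SiMe3)2 (0.95 equiv), THF, −78 → 0 °C; then −78 °C, 2-(phenylsulfonyl)-3-phenyloxaziridine; AcOH quench at −78 °C
Reagents that add atoms: 2-(phenylsulfonyl)-3-phenyloxaziridine, O=S(=O)(c1ccccc1)N1OC1c1ccccc1
Why: Equilibrating γ-deprotonation at C9 gives the fully endocyclic dienolate, which the Davis oxidation hydroxylates at the α-carbon C7 from the α face (the β face is shielded by the C10 and C4β methyl groups), setting 7α-OH and the Δ8 alkene.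

Step 12
Reactants: 16 7α-hydroxy-13-(4-methoxybenzyloxy)-14,15,16-trinorlabd-8-en-6-one
Product: 17 13-(4-methoxybenzyloxy)-14,15,16-trinorlabd-8-ene-6β,7α-diol
Conditions: NaBH4, CeCl3·7H2O, MeOH, −40 °C
Reagents that add atoms: none
Why: Luche-type 1,2-reduction: the β face of C6 is blocked by the two syn-axial methyl groups (C4β and C10), so hydride adds from the α face (also the face of the 7α-oxygen) and sets the axial 6β-OH.

Step 13
Reactants: 17 13-(4-methoxybenzyloxy)-14,15,16-trinorlabd-8-ene-6β,7α-diol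
Product: 18 7α-(tert-butyldimethylsilyloxy)-13-(4-methoxybenzyloxy)-14,15,16-trinorlabd-8-en-6β-ol
Conditions: TBSCl, imidazole, DMF, rt
Reagents that add atoms: tert-butyldimethylsilyl chloride, CC(C)(C)[Si](C)(C)Cl
Why: Silylation takes the accessible allylic 7α-OH; the 6β-OH, syn-axial to two methyl groups, does not react, and trans-diaxial geometry rules out silyl migration.

Step 14
Reactants: 18 7α-(tert-butyldimethylsilyloxy)-13-(4-methoxybenzyloxy)-14,15,16-trinorlabd-8-en-6β-ol
Product: 19 7α-(tert-butyldimethylsilyloxy)-14,15,16-trinorlabd-8-ene-6β,13-diol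
Conditions: DDQ, CH2Cl2/pH 7 buffer, 0 °C
Reagents that add atoms: none
Why: Oxidative cleavage of the PMB ether by DDQ under buffered conditions leaves the silyl ether, the tetrasubstituted alkene and the hindered alcohol untouched.

Step 15
Reactants: 19 7α-(tert-butyldimethylsilyloxy)-14,15,16-trinorlabd-8-ene-6β,13-diol
Product: 21 7α-(tert-butyldimethylsilyloxy)-6β-hydroxy-14,15,16-trinorlabd-8-en-13-oic acid, via aldehyde 20 (not isolated)
Conditions: TEMPO (cat.), PhI(OAc)2, MeCN/H2O, rt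
Reagents that add atoms: water, O
Why: Oxoammonium-mediated oxidation of the primary alcohol through the aldehyde hydrate gives the acid; the hindered secondary 6β-OH is not oxidised.

Step 16
Reactants: 21 7α-(tert-butyldimethylsilyloxy)-6β-hydroxy-14,15,16-trinorlabd-8-en-13-oic acid
Product: 22 1-[7α-(tert-butyldimethylsilyloxy)-6β-hydroxy-14,15,16-trinorlabd-8-en-13-oyl]imidazole
Conditions: 1,1'-carbonyldiimidazole (1.05 equiv), THF, rt
Reagents that add atoms: 1,1'-carbonyldiimidazole, O=C(n1ccnc1)n1ccnc1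
Why: Acid activation as the N-acylimidazole; the hindered 6β-OH does not react with the reagent at room temperature.

Step 17
Reactants: 22 1-[7α-(tert-butyldimethylsilyloxy)-6β-hydroxy-14,15,16-trinorlabd-8-en-13-oyl]imidazole; 23 potassium ethyl malonate
Product: 26 ethyl 7α-(tert-butyldimethylsilyloxy)-6β-hydroxy-13-oxo-16-norlabd-8-en-15-oate, via magnesium malonate enolate 24 (not isolated), via acylmalonic half-ester 25 (not isolated)
Conditions: 23, MgCl2, Et3N, MeCN, rt; then 22 in THF, rt → 40 °C; aq. HCl (1 M), 0 °C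
Reagents that add atoms: none
Why: Key step, an intermolecular crossed Claisen condensation (Masamune–Brooks, decarboxylative): the magnesium malonate enolate is C-acylated by the acylimidazole to form the C13–C14 bond, and loss of CO2 on acidification gives the β-keto ester.

Step 18
Reactants: 26 ethyl 7α-(tert-butyldimethylsilyloxy)-6β-hydroxy-13-oxo-16-norlabd-8-en-15-oate
Product: 28 ethyl (13Z)-13-(diethoxyphosphoryloxy)-7α-(tert-butyldimethylsilyloxy)-6β-hydroxy-16-norlabda-8,13-dien-15-oate, via sodium enolate 27 (not isolated)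
Conditions: NaH (1.05 equiv), Et2O, 0 °C; then ClP(O)(OEt)2
Reagents that add atoms: diethyl chlorophosphate, CCOP(=O)(Cl)OCC
Why: The chelated sodium enolate of the β-keto ester in ether is O-phosphorylated to the Z enol phosphate (phosphate cis to the ester); one equivalent of base leaves the far less acidic 6β-OH alone.

Step 19
Reactants: 28 ethyl (13Z)-13-(diethoxyphosphoryloxy)-7α-(tert-butyldimethylsilyloxy)-6β-hydroxy-16-norlabda-8,13-dien-15-oate
Product: 29 ethyl (13E)-7α-(tert-butyldimethylsilyloxy)-6β-hydroxylabda-8,13-dien-15-oate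
Conditions: Me2CuLi (from MeLi and CuI, 3.5 equiv), Et2O, −78 → −45 °C
Reagents that add atoms: lithium dimethylcuprate, [Li+].C[Cu-]C
Why: Addition–elimination of the cuprate on the β-phosphoryloxy enoate proceeds with retention of alkene geometry, placing the new C16 methyl cis to the ester and giving the 13E alkene.

Step 20
Reactants: 29 ethyl (13E)-7α-(tert-butyldimethylsilyloxy)-6β-hydroxylabda-8,13-dien-15-oate
Product: 30 (13E)-7α-(tert-butyldimethylsilyloxy)labda-8,13-diene-6β,15-diol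
Conditions: i-Bu2AlH (4 equiv), CH2Cl2, −78 °C; then aq. potassium sodium tartrate (KNaC4H4O6)
Reagents that add atoms: none
Why: 1,2-reduction of the conjugated ester by the aluminium hydride gives the allylic alcohol without changing the alkene geometry.

Step 21
Reactants: 30 (13E)-7α-(tert-butyldimethylsilyloxy)labda-8,13-diene-6β,15-diol
Product: 31 (13E)-7α,15-bis(tert-butyldimethylsilyloxy)labda-8,13-dien-6β-ol
Conditions: TBSCl, imidazole, CH2Cl2, 0 °C
Reagents that add atoms: tert-butyldimethylsilyl chloride, CC(C)(C)[Si](C)(C)Cl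
Why: Silylation is selective for the primary allylic alcohol, so the hindered 6β-OH is the only hydroxyl left free.

Step 22
Reactants: 31 (13E)-7α,15-bis(tert-butyldimethylsilyloxy)labda-8,13-dien-6β-ol
Product: 32 (13E)-7α,15-bis(tert-butyldimethylsilyloxy)labda-8,13-dien-6β-yl 3-methylbutanoate
Conditions: 3-methylbutanoic anhydride, DMAP (2 equiv), Et3N, toluene, 60 °C
Reagents that add atoms: 3-methylbutanoic (isovaleric) anhydride, CC(C)CC(=O)OC(=O)CC(C)C
Why: DMAP-catalysed acyl transfer (Steglich-type) under forcing conditions esterifies the only free hydroxyl, the axial 6β-OH, with retention at C6.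

Step 23
Reactants: 32 (13E)-7α,15-bis(tert-butyldimethylsilyloxy)labda-8,13-dien-6β-yl 3-methylbutanoate
Product: 33 (13E)-7α,15-dihydroxylabda-8,13-dien-6β-yl 3-methylbutanoate (target)
Conditions: HF·pyridine, pyridine, THF, 0 °C → rt
Reagents that add atoms: none
Why: Buffered fluoride cleavage removes both silyl ethers; the ester cannot migrate because the 6β and 7α oxygens are trans-diaxial.

## Compound list

1 | (−)-sclareol, (13R)-labd-14-ene-8α,13-diol | C[C@]1(O)[C@H](CC[C@@](C)(O)C=C)[C@@]2(C)CCCC(C)(C)[C@@H]2CC1 | starting material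
2 | 8α-hydroxy-14,15-dinorlabdan-13-one | C[C@]1(O)[C@H](CCC(C)=O)[C@@]2(C)CCCC(C)(C)[C@@H]2CC1 | intermediate
3 | 16,16,16-tribromo-8α-hydroxy-14,15-dinorlabdan-13-one | C[C@]1(O)[C@H](CCC(=O)C(Br)(Br)Br)[C@@]2(C)CCCC(C)(C)[C@@H]2CC1 | intermediate (not isolated)
4 | 8α-hydroxy-14,15,16-trinorlabdan-13-oic acid | C[C@]1(O)[C@H](CCC(=O)O)[C@@]2(C)CCCC(C)(C)[C@@H]2CC1 | intermediate
5 | 14,15,16-trinorlabdane-8α,13-diol | C[C@]1(O)[C@H](CCCO)[C@@]2(C)CCCC(C)(C)[C@@H]2CC1 | intermediate
6 | 13-(4-methoxybenzyloxy)-14,15,16-trinorlabdan-8α-ol | C[C@]1(O)[C@H](CCCOCc3ccc(OC)cc3)[C@@]2(C)CCCC(C)(C)[C@@H]2CC1 | intermediate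
7 | 13-(4-methoxybenzyloxy)-14,15,16-trinorlabd-8(17)-ene | C=C1[C@H](CCCOCc3ccc(OC)cc3)[C@@]2(C)CCCC(C)(C)[C@@H]2CC1 | intermediate
8 | 13-(4-methoxybenzyloxy)-14,15,16-trinorlabdane-8α,17-diol | OC[C@]1(O)[C@H](CCCOCc3ccc(OC)cc3)[C@@]2(C)CCCC(C)(C)[C@@H]2CC1 | intermediate (not isolated)
9 | 13-(4-methoxybenzyloxy)-14,15,16,17-tetranorlabdan-8-one | O=C1[C@H](CCCOCc3ccc(OC)cc3)[C@@]2(C)CCCC(C)(C)[C@@H]2CC1 | intermediate
10 | lithium 13-(4-methoxybenzyloxy)-14,15,16,17-tetranorlabd-7-en-8-olate | [Li+].[O-]C=1[C@H](CCCOCc3ccc(OC)cc3)[C@@]2(C)CCCC(C)(C)[C@@H]2CC=1 | intermediate (not isolated)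
11 | 13-(4-methoxybenzyloxy)-8-(trimethylsilyloxy)-14,15,16,17-tetranorlabd-7-ene | C[Si](C)(C)OC=1[C@H](CCCOCc3ccc(OC)cc3)[C@@]2(C)CCCC(C)(C)[C@@H]2CC=1 | intermediate
12 | 13-(4-methoxybenzyloxy)-14,15,16,17-tetranorlabd-6-en-8-one | O=C1[C@H](CCCOCc3ccc(OC)cc3)[C@@]2(C)CCCC(C)(C)[C@@H]2C=C1 | intermediate
13 | 13-(4-methoxybenzyloxy)-14,15,16-trinorlabd-6-en-8-ol (C8 epimers; C8 left open in the SMILES) | CC1(O)[C@H](CCCOCc3ccc(OC)cc3)[C@@]2(C)CCCC(C)(C)[C@@H]2C=C1 | intermediate
14 | 13-(4-methoxybenzyloxy)-14,15,16-trinorlabd-7-en-6-one | CC=1[C@H](CCCOCc3ccc(OC)cc3)[C@@]2(C)CCCC(C)(C)[C@@H]2C(=O)C=1 | intermediate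
15 | potassium 13-(4-methoxybenzyloxy)-14,15,16-trinorlabda-6,8-dien-6-olate | [K+].CC1=C(CCCOCc3ccc(OC)cc3)[C@@]2(C)CCCC(C)(C)[C@@H]2C([O-])=C1 | intermediate (not isolated)
16 | 7α-hydroxy-13-(4-methoxybenzyloxy)-14,15,16-trinorlabd-8-en-6-one | CC1=C(CCCOCc3ccc(OC)cc3)[C@@]2(C)CCCC(C)(C)[C@@H]2C(=O)[C@H]1O | intermediate
17 | 13-(4-methoxybenzyloxy)-14,15,16-trinorlabd-8-ene-6β,7α-diol | CC1=C(CCCOCc3ccc(OC)cc3)[C@@]2(C)CCCC(C)(C)[C@@H]2[C@H](O)[C@H]1O | intermediate
18 | 7α-(tert-butyldimethylsilyloxy)-13-(4-methoxybenzyloxy)-14,15,16-trinorlabd-8-en-6β-ol | CC1=C(CCCOCc3ccc(OC)cc3)[C@@]2(C)CCCC(C)(C)[C@@H]2[C@H](O)[C@H]1O[Si](C)(C)C(C)(C)C | intermediate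
19 | 7α-(tert-butyldimethylsilyloxy)-14,15,16-trinorlabd-8-ene-6β,13-diol | CC1=C(CCCO)[C@@]2(C)CCCC(C)(C)[C@@H]2[C@H](O)[C@H]1O[Si](C)(C)C(C)(C)C | intermediate
20 | 7α-(tert-butyldimethylsilyloxy)-6β-hydroxy-14,15,16-trinorlabd-8-en-13-al | CC1=C(CCC=O)[C@@]2(C)CCCC(C)(C)[C@@H]2[C@H](O)[C@H]1O[Si](C)(C)C(C)(C)C | intermediate (not isolated)
21 | 7α-(tert-butyldimethylsilyloxy)-6β-hydroxy-14,15,16-trinorlabd-8-en-13-oic acid | CC1=C(CCC(=O)O)[C@@]2(C)CCCC(C)(C)[C@@H]2[C@H](O)[C@H]1O[Si](C)(C)C(C)(C)C | intermediate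
22 | 1-[7α-(tert-butyldimethylsilyloxy)-6β-hydroxy-14,15,16-trinorlabd-8-en-13-oyl]imidazole | CC1=C(CCC(=O)n3ccnc3)[C@@]2(C)CCCC(C)(C)[C@@H]2[C@H](O)[C@H]1O[Si](C)(C)C(C)(C)C | intermediate
23 | potassium ethyl malonate | [K+].[O-]C(=O)CC(=O)OCC | starting material
24 | magnesium enolate of ethyl malonate (carboxylate enolate dianion) | [Mg+2].[O-]C(=O)[CH-]C(=O)OCC | intermediate (not isolated)
25 | 2-(ethoxycarbonyl)-3-oxo acid from C-acylation of 24 by 22 (malonyl CH not configurationally defined) | CC1=C(CCC(=O)C(C(=O)O)C(=O)OCC)[C@@]2(C)CCCC(C)(C)[C@@H]2[C@H](O)[C@H]1O[Si](C)(C)C(C)(C)C | intermediate (not isolated)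
26 | ethyl 7α-(tert-butyldimethylsilyloxy)-6β-hydroxy-13-oxo-16-norlabd-8-en-15-oate | CC1=C(CCC(=O)CC(=O)OCC)[C@@]2(C)CCCC(C)(C)[C@@H]2[C@H](O)[C@H]1O[Si](C)(C)C(C)(C)C | intermediate
27 | sodium (13Z)-enolate of 26 | [Na+].CC1=C(CC/C([O-])=C/C(=O)OCC)[C@@]2(C)CCCC(C)(C)[C@@H]2[C@H](O)[C@H]1O[Si](C)(C)C(C)(C)C | intermediate (not isolated)
28 | ethyl (13Z)-13-(diethoxyphosphoryloxy)-7α-(tert-butyldimethylsilyloxy)-6β-hydroxy-16-norlabda-8,13-dien-15-oate | CC1=C(CC/C(OP(=O)(OCC)OCC)=C/C(=O)OCC)[C@@]2(C)CCCC(C)(C)[C@@H]2[C@H](O)[C@H]1O[Si](C)(C)C(C)(C)C | intermediate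
29 | ethyl (13E)-7α-(tert-butyldimethylsilyloxy)-6β-hydroxylabda-8,13-dien-15-oate | CC1=C(CC/C(C)=C/C(=O)OCC)[C@@]2(C)CCCC(C)(C)[C@@H]2[C@H](O)[C@H]1O[Si](C)(C)C(C)(C)C | intermediate
30 | (13E)-7α-(tert-butyldimethylsilyloxy)labda-8,13-diene-6β,15-diol | CC1=C(CC/C(C)=C/CO)[C@@]2(C)CCCC(C)(C)[C@@H]2[C@H](O)[C@H]1O[Si](C)(C)C(C)(C)C | intermediate
31 | (13E)-7α,15-bis(tert-butyldimethylsilyloxy)labda-8,13-dien-6β-ol | CC1=C(CC/C(C)=C/CO[Si](C)(C)C(C)(C)C)[C@@]2(C)CCCC(C)(C)[C@@H]2[C@H](O)[C@H]1O[Si](C)(C)C(C)(C)C | intermediate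
32 | (13E)-7α,15-bis(tert-butyldimethylsilyloxy)labda-8,13-dien-6β-yl 3-methylbutanoate | CC1=C(CC/C(C)=C/CO[Si](C)(C)C(C)(C)C)[C@@]2(C)CCCC(C)(C)[C@@H]2[C@H](OC(=O)CC(C)C)[C@H]1O[Si](C)(C)C(C)(C)C | intermediate
33 | (13E)-7α,15-dihydroxylabda-8,13-dien-6β-yl 3-methylbutanoate (CNP0173680.1) | CC1=C(CC/C(C)=C/CO)[C@@]2(C)CCCC(C)(C)[C@@H]2[C@H](OC(=O)CC(C)C)[C@H]1O | target

## Step count and risks

Total: 23 steps. Longest linear sequence: 23 steps from sclareol 1; fragment 23 is bought.

Steps most likely to fail: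

Step 11 (dienolate hydroxylation). Deprotonation may occur at C17 or C5 instead of C9, oxygen may enter at C9 or from the β face, and the α-ketol product can shift under base. The fallback sets out from enone 14. TBSOTf and Et3N (CH2Cl2, 0 °C → rt) give the thermodynamic silyl dienol ether 6-(tert-butyldimethylsilyloxy)-13-(4-methoxybenzyloxy)-14,15,16-trinorlabda-6,8-diene F3. Catalytic OsO4 with N-methylmorpholine N-oxide (acetone/H2O, 0 °C) then dihydroxylates the trisubstituted enol ether C6=C7 bond from the α face. The bulky osmium reagent avoids the tetrasubstituted C8=C9 bond next to quaternary C10. Loss of the silyl group from the C6 hemiketal gives the 7α-hydroxy ketone, and the route is rejoined at 16.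

Step 10 (oxidative transposition). Transfer of the chromate to the hindered C6 may be slow, and the tertiary allylic alcohol can instead dehydrate to dienes. The fallback sets out from ketone 9. KN(SiMe3)2 and PhNTf2 (THF, −78 °C) give the kinetic enol triflate 13-(4-methoxybenzyloxy)-14,15,16,17-tetranorlabd-7-en-8-yl trifluoromethanesulfonate F1. Fe(acac)3-catalysed cross-coupling with MeMgBr (THF/NMP, −20 °C) gives 13-(4-methoxybenzyloxy)-14,15,16-trinorlabd-7-ene F2 with the alkene position fixed. Allylic oxidation of the C6 methylene with CrO3·3,5-dimethylpyrazole (CH2Cl2, −20 °C) then gives the enone, and the route is rejoined at 14.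

Step 22 (acylation of the 6β-OH). The hydroxyl is axial and syn to two methyl groups, so the bulky N-acylpyridinium may not reach it. The fallback sets out from alcohol 31. The alcohol is converted to its lithium alkoxide (LiN(SiMe3)2, THF, −78 °C) and added to isopropylketene F4, generated in the same flask from 3-methylbutanoyl chloride and i-Pr2NEt. The linear ketene carbon is far less demanding than an acylpyridinium, and protonation of the resulting ester enolate gives the isovalerate, so the route is rejoined at 32.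

## Further compounds

F1 | step 10 | 13-(4-methoxybenzyloxy)-14,15,16,17-tetranorlabd-7-en-8-yl trifluoromethanesulfonate | O=S(=O)(OC=1[C@H](CCCOCc3ccc(OC)cc3)[C@@]2(C)CCCC(C)(C)[C@@H]2CC=1)C(F)(F)F
F2 | step 10 | 13-(4-methoxybenzyloxy)-14,15,16-trinorlabd-7-ene | CC=1[C@H](CCCOCc3ccc(OC)cc3)[C@@]2(C)CCCC(C)(C)[C@@H]2CC=1
F3 | step 11 | 6-(tert-butyldimethylsilyloxy)-13-(4-methoxybenzyloxy)-14,15,16-trinorlabda-6,8-diene | CC1=C(CCCOCc3ccc(OC)cc3)[C@@]2(C)CCCC(C)(C)[C@@H]2C(O[Si](C)(C)C(C)(C)C)=C1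
F4 | step 22 | isopropylketene (3-methylbut-1-en-1-one) | CC(C)C=C=O
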